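## Structural features

The target has two six-membered rings joined by one C(sp3)–C(sp2) bond. Ring A is a p-menthane cyclohexane: C1 = C(OH)CH3, C2 = CH bearing ring B, C3, C4 = CH bearing the isopropenyl carbon C8, C5, C6, with C7 the methyl on C1. Ring B is a fully substituted, enolised cyclohexane-1,3,5-trione: C1′ is bonded to C2, C2′/C4′/C6′ are oxygenated, C3′ carries isobutyryl and C5′ is quaternary with two prenyl groups.

All three stereocentres lie on ring A: C1 (R) and C2 (R) are adjacent, and C4 (S) is 1,3 to C2 and 1,4 to C1. In the chair the methyl, ring B and the isopropenyl group are all equatorial, and the C1–OH is axial and cis to ring B.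

The fragile groups are the tertiary C1–OH, which sits syn to an enol OH and can close to a dihydrofuran or eliminate under acid, the three electron-rich alkenes, and the acidic, ambident β-triketone.

The real difficulty is the congested C2–C1′ bond together with the stereotriad. Ring B is a natural nucleophile, but attack on a C1/C2 epoxide is anti and puts the C1 oxygen trans to ring B, the opposite of the target. C4 is too remote to control C1 in any alkene addition.

Without C7, ring A is a 2-substituted 4-isopropenylcyclohexanone. Its parent ketone is achiral with enantiotopic α-carbons C2 and C6, a substituent at C2 is epimerisable to the all-equatorial cis arrangement, and methyl addition can then set C1 from the ring conformation.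

The key step exploits the atoms C2, C3, C4 and C8. An extra bond C2–C8, absent from the target, closes a cyclobutane and turns ring A into the bicyclo[3.1.1]heptane of nopinone, in which C2 is a bridgehead. Breaking that bond releases the strain, makes C8 the isopropenyl carbon, and makes C2, and only C2, an enol carbon.

## Logic of the disconnections

**15 ⇒ 13 (through 14).** The two C5′–CH2 bonds to the prenyl groups are cut. The dearomatised triketone and its prenyl alkenes would not survive organometallic or acidic steps, so they are made last. Ring B becomes an aromatic acylphloroglucinol. The forward step must alkylate twice at carbon C5′, not at oxygen and not at C1′.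

**13 ⇒ 10 (through 12).** The C3′–C(=O) bond of the isobutyryl group is cut and the three phenols are masked as acetal ethers. Anionic acylation avoids Lewis-acid Friedel–Crafts conditions, which the tertiary alcohol and the isopropenyl group would not tolerate. The aryl group becomes a symmetric trioxygenated ring. The forward steps need lithiation only between two acetal ethers, and acetal removal without ionising C1–OH.

**10 ⇒ 9.** The C1–C7 bond is cut. C1 is 1,4 to C4, so it is best set by the chair of a ketone. This removes the quaternary stereocentre and makes C2 epimerisable. The methyl nucleophile must add rather than enolise, and must enter equatorially.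

**9 ⇒ 6 + 3.** The C2–C1′ bond is cut. Both carbons are natural nucleophiles (enol carbon and phloroglucinol carbon), so the arene is used as the electrophile 3 under palladium catalysis. The molecule splits into two halves of similar size, and C2 needs no kinetic control. The parent ketone of 6 is achiral, so the coupling must occur only at the enol carbon of 6 and the double bond must not migrate; any regiochemical leak is racemisation.

**6 ⇒ 4 (key).** In the retrosynthetic direction the bond C2–C8 is formed, closing the cyclobutane. The forward fragmentation cleaves it, creating the C1=C2 enol and the C8=C9 alkene. A chiral, regiodefined enol ether of an achiral ketone is traced in one step to a commercial enantiopure ketone. The forward step must cleave the bond to the gem-dimethyl carbon, must not allow acid-mediated loss of the enol ether, and must eliminate toward a methyl group.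

**3 ⇒ 2 ⇒ 1.** The C–Br bond and the three O–CH2 bonds are cut, leading to the symmetric triphenol. Monobromination must stop after one substitution.

## Other disconnections considered

Alternative 1: This is the first idea. Cut C2–C1′ with natural polarity: Lewis-acid opening of (1R,2S,4S)-limonene 1,2-oxide A1 by the diprenylated acyl triketone A2 (or its aromatic precursor) at C2. Epoxide opening is anti, so the C1 oxygen and the new C–C bond end up trans. The Fürst–Plattner-allowed attack at C2 of A1 would give A3, the C2 epimer of the target. The other epoxide diastereomer would need a non-diaxial attack and would give the C1 epimer. C2 cannot be corrected afterwards, and the Lewis acid also invites attack at tertiary C1, epoxide rearrangement and O-alkylation. The chosen plan sets the cis C1–O/C2–C relation by ring conformation instead.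

Alternative 2: Cut C2–C1′ by a [3,3] shift: aromatic Claisen rearrangement of the aryl perillyl ether A4 to the 2-aryl-p-mentha-1(7),8-diene A5, then Markovnikov hydration of C1=C7. This keeps all ten terpene carbons. However, the facial selectivity at C2 rests only on the remote C4 substituent. A chair-like transition state forms the new bond axially, trans to an equatorial isopropenyl. C2 is then fixed for good. The hydration must also distinguish two 1,1-disubstituted alkenes and place OH cis to the arene. That leaves three unsecured selectivities, against thermodynamic control at C2 and conformational control at C1 in the chosen plan.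

Alternative 3: The same strain-release idea in the reverse order. Ozonolysis of (+)-β-pinene A6 gives (1S,5R)-nopinone A7. Palladium α-arylation at C3 (the bridgehead cannot enolise) gives A8, and Lewis-acid fragmentation of A8 gives 8 and then 9. The regiochemistry is beyond doubt. The drawbacks are the scarce enantiomer and one more step, and a cationic fragmentation run in the presence of three acetal ethers and a very nucleophilic arene. That invites acetal loss with benzofuran formation at the ketone, and Friedel–Crafts capture of the C8 cation. The chosen plan fragments the bare ketone 4, the cheap enantiomer, and accepts in exchange that the enol regiochemistry of 6 must be preserved.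

Key step: step 3

Assumptions: ring B is drawn as one enol tautomer of a freely equilibrating β-triketone. Compound 4 is the commercial (1R,5S) enantiomer, (+)-nopinone, and 1 is commercial.

## Steps

Step 1
Reactants: 1 phloroglucinol (benzene-1,3,5-triol)
Product: 2 1,3,5-tris(methoxymethoxy)benzene
Conditions: NaH (3.6 equiv), DMF, 0 °C; MOMCl (3.5 equiv), 0 °C → rt
Reagents that add atoms: chloromethyl methyl ether, COCCl
Why: Williamson O-alkylation of the triphenoxide with a hard α-chloro ether should go at oxygen; the acetal ethers withstand fluoride, Grignard and organolithium reagents and later direct the ortho-lithiation.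

Step 2
Reactants: 2 1,3,5-tris(methoxymethoxy)benzene
Product: 3 2-bromo-1,3,5-tris(methoxymethoxy)benzene
Conditions: NBS (1.0 equiv), CH2Cl2, 0 °C, dark
Reagents that add atoms: N-bromosuccinimide, O=C1CCC(=O)N1Br
Why: Electrophilic aromatic bromination of a triply activated arene; the three free positions are equivalent, and one equivalent of NBS at 0 °C should stop at the monobromide because the first bromine deactivates and crowds the ring.

Step 3
Reactants: 4 (+)-nopinone, (1R,5S)-6,6-dimethylbicyclo[3.1.1]heptan-2-one
Product: 6 trimethyl{[(4S)-4-(prop-1-en-2-yl)cyclohex-1-en-1-yl]oxy}silane, via tertiary iodide enol ether 5 (not isolated)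
Conditions: TMSI (1.05 equiv), CH2Cl2, −40 → 0 °C, no base; then DBU (2.5 equiv), 0 °C → rt; pentane, filtration, distillation (no aqueous work-up)
Reagents that add atoms: iodotrimethylsilane, C[Si](C)(C)I
Why: Silylation of the carbonyl oxygen by TMSI gives a silyloxycarbenium ion whose empty p orbital overlaps with the strained C1–C6 bond of the cyclobutane (C2–C8 in target numbering); this bond breaks heterolytically (retro-Prins, Grob-type fragmentation) with release of the cyclobutane strain, the tertiary cation is captured by iodide to give 5, and DBU then removes HI by E2 and scavenges acid. The closest known reaction types are the Lewis-acid cleavage of this same bond of 4 under acetylating conditions and the silyl-iodide opening of cyclopropyl ketones to γ-iodo silyl enol ethers. No ring is closed and no stereocentre is created: the bridgehead C5 of 4 is untouched and becomes C4 (S), while the former bridgehead C1 becomes the enol carbon C2. The enol double bond can arise only at the carbon that loses the bond, so 6 should be a single regioisomer; since its parent ketone is achiral, this regiochemistry is the whole stereochemical content that step 4 turns into the C2/C4 pattern. Three selectivities are needed: cleavage of C1–C6 and not C1–C7 (tertiary against primary cation, secured by the gem-dimethyl group); no ordinary enol silylation toward C3 (secured by running the cleavage without base, so that this path stays reversible); and elimination toward a methyl group and not the ring methine (six exposed hydrogens against one hindered hydrogen, with a bulky amidine base).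

Step 4
Reactants: 6 trimethyl{[(4S)-4-(prop-1-en-2-yl)cyclohex-1-en-1-yl]oxy}silane; 3 2-bromo-1,3,5-tris(methoxymethoxy)benzene
Product: 9 (2R,4S)-4-(prop-1-en-2-yl)-2-[2,4,6-tris(methoxymethoxy)phenyl]cyclohexan-1-one, via tributyltin enolate 7 (not isolated), via trans ketone epimer 8 (not isolated)
Conditions: Pd2(dba)3 (2.5 mol %), P(t-Bu)3 (10 mol %), Bu3SnF (1.5 equiv), toluene, 85 °C; then K2CO3, MeOH, rt
Reagents that add atoms: none
Why: Palladium-catalysed α-arylation of a silyl enol ether through its tin enolate (Buchwald–Hartwig-type ketone arylation) joins two carbons that are both natural nucleophiles and should react only at the enol carbon C2, so the double-bond position of 6 becomes absolute configuration. The new α-aryl methine is epimerisable, and base equilibration should convert 8 into 9 because only the cis isomer can hold the aryl and isopropenyl groups both equatorial.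

Step 5
Reactants: 9 (2R,4S)-4-(prop-1-en-2-yl)-2-[2,4,6-tris(methoxymethoxy)phenyl]cyclohexan-1-one
Product: 10 (1R,2R,4S)-1-methyl-4-(prop-1-en-2-yl)-2-[2,4,6-tris(methoxymethoxy)phenyl]cyclohexan-1-ol
Conditions: anhydrous CeCl3 (3 equiv), MeMgBr (3 equiv), THF, −78 → 0 °C; aq NH4Cl
Reagents that add atoms: methylmagnesium bromide, C[Mg]Br
Why: 1,2-Addition of an organocerium reagent, which should add to the enolisable α-aryl ketone instead of deprotonating it. In the chair with aryl and isopropenyl equatorial, a methyl nucleophile should enter equatorially, trans to the neighbouring aryl group, giving the axial C1–OH cis to the arene (1R).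

Step 6
Reactants: 10 (1R,2R,4S)-1-methyl-4-(prop-1-en-2-yl)-2-[2,4,6-tris(methoxymethoxy)phenyl]cyclohexan-1-ol
Product: 12 1-{3-[(1R,2R,5S)-2-hydroxy-2-methyl-5-(prop-1-en-2-yl)cyclohexyl]-2,4,6-tris(methoxymethoxy)phenyl}-2-methylpropan-1-one, via dilithiated aryllithium alkoxide 11 (not isolated)
Conditions: n-BuLi (2.5 equiv), THF, 0 °C, 1 h; then i-PrC(O)N(OMe)Me (1.5 equiv), −78 °C → rt; aq NH4Cl
Reagents that add atoms: N-methoxy-N-methyl-2-methylpropanamide, CC(C)C(=O)N(C)OC
Why: After deprotonation of the alcohol, directed ortho-metalation should occur between two OMOM groups (the two open ring positions are equivalent by rotation about C2–C1′), followed by a Weinreb ketone synthesis whose chelated tetrahedral intermediate prevents over-addition. No Lewis acid touches the tertiary alcohol or the isopropenyl group.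

Step 7
Reactants: 12 1-{3-[(1R,2R,5S)-2-hydroxy-2-methyl-5-(prop-1-en-2-yl)cyclohexyl]-2,4,6-tris(methoxymethoxy)phenyl}-2-methylpropan-1-one
Product: 13 1-{2,4,6-trihydroxy-3-[(1R,2R,5S)-2-hydroxy-2-methyl-5-(prop-1-en-2-yl)cyclohexyl]phenyl}-2-methylpropan-1-one
Conditions: HCl (1 M in MeOH), 0 °C → rt, monitored and quenched with NaHCO3 on completion
Reagents that add atoms: none
Why: Acid-catalysed transacetalisation of the three aryl methoxymethyl ethers to methanol; aryl acetals of an electron-rich ring should cleave under dilute acid at or below room temperature. Ionisation of the tertiary C1–OH or protonation of the isopropenyl group needs stronger acid, so the stereocentres should stay intact.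

Step 8
Reactants: 13 1-{2,4,6-trihydroxy-3-[(1R,2R,5S)-2-hydroxy-2-methyl-5-(prop-1-en-2-yl)cyclohexyl]phenyl}-2-methylpropan-1-one
Product: 15 3,5-dihydroxy-4-[(1R,2R,5S)-2-hydroxy-2-methyl-5-(prop-1-en-2-yl)cyclohexyl]-2-(2-methylpropanoyl)-6,6-bis(3-methylbut-2-en-1-yl)cyclohexa-2,4-dien-1-one (the target), via monoprenyl acylphloroglucinol 14 (not isolated)
Conditions: NaOMe (3.2 equiv), MeOH, −10 → 0 °C; prenyl bromide (2.2 equiv) added slowly; aq citric acid to pH 4
Reagents that add atoms: prenyl bromide (1-bromo-3-methylbut-2-ene), CC(C)=CCBr
Why: C-Alkylation of the acylphloroglucinolate in a protic medium, the alkylative dearomatisation used for lupulone-type compounds. The first prenyl group should enter the only free ring position C5′, and the second the same carbon, because the alternative C1′ carries the bulky secondary cyclohexyl group. Methoxide does not deprotonate the tertiary alcohol and no stereocentre is touched.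

## Compound list

1 | phloroglucinol (benzene-1,3,5-triol) | Oc1cc(O)cc(O)c1 | starting material
2 | 1,3,5-tris(methoxymethoxy)benzene | COCOc1cc(OCOC)cc(OCOC)c1 | intermediate
3 | 2-bromo-1,3,5-tris(methoxymethoxy)benzene | COCOc1cc(OCOC)c(Br)c(OCOC)c1 | intermediate
4 | (+)-nopinone, (1R,5S)-6,6-dimethylbicyclo[3.1.1]heptan-2-one | CC1(C)[C@H]2CCC(=O)[C@@H]1C2 | starting material
5 | {[(4S)-4-(2-iodopropan-2-yl)cyclohex-1-en-1-yl]oxy}trimethylsilane (tertiary iodide enol ether) | CC(C)(I)[C@H]1CCC(O[Si](C)(C)C)=CC1 | intermediate
6 | trimethyl{[(4S)-4-(prop-1-en-2-yl)cyclohex-1-en-1-yl]oxy}silane | C=C(C)[C@H]1CCC(O[Si](C)(C)C)=CC1 | intermediate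
7 | tributyl{[(4S)-4-(prop-1-en-2-yl)cyclohex-1-en-1-yl]oxy}stannane (tin enolate, O-bound form) | C=C(C)[C@H]1CCC(O[Sn](CCCC)(CCCC)CCCC)=CC1 | intermediate
8 | (2S,4S)-4-(prop-1-en-2-yl)-2-[2,4,6-tris(methoxymethoxy)phenyl]cyclohexan-1-one (trans epimer) | C=C(C)[C@H]1CCC(=O)[C@H](c2c(OCOC)cc(OCOC)cc2OCOC)C1 | intermediate
9 | (2R,4S)-4-(prop-1-en-2-yl)-2-[2,4,6-tris(methoxymethoxy)phenyl]cyclohexan-1-one (cis) | C=C(C)[C@H]1CCC(=O)[C@@H](c2c(OCOC)cc(OCOC)cc2OCOC)C1 | intermediate
10 | (1R,2R,4S)-1-methyl-4-(prop-1-en-2-yl)-2-[2,4,6-tris(methoxymethoxy)phenyl]cyclohexan-1-ol | C=C(C)[C@H]1CC[C@@](C)(O)[C@@H](c2c(OCOC)cc(OCOC)cc2OCOC)C1 | intermediate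
11 | lithium alkoxide of 10, lithiated at the ring carbon between two OMOM groups | C=C(C)[C@H]1CC[C@@](C)(O[Li])[C@@H](c2c(OCOC)c([Li])c(OCOC)cc2OCOC)C1 | intermediate
12 | 1-{3-[(1R,2R,5S)-2-hydroxy-2-methyl-5-(prop-1-en-2-yl)cyclohexyl]-2,4,6-tris(methoxymethoxy)phenyl}-2-methylpropan-1-one | C=C(C)[C@H]1CC[C@@](C)(O)[C@@H](c2c(OCOC)c(C(=O)C(C)C)c(OCOC)cc2OCOC)C1 | intermediate
13 | 1-{2,4,6-trihydroxy-3-[(1R,2R,5S)-2-hydroxy-2-methyl-5-(prop-1-en-2-yl)cyclohexyl]phenyl}-2-methylpropan-1-one | C=C(C)[C@H]1CC[C@@](C)(O)[C@@H](c2c(O)c(C(=O)C(C)C)c(O)cc2O)C1 | intermediate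
14 | 1-{2,4,6-trihydroxy-3-[(1R,2R,5S)-2-hydroxy-2-methyl-5-(prop-1-en-2-yl)cyclohexyl]-5-(3-methylbut-2-en-1-yl)phenyl}-2-methylpropan-1-one | C=C(C)[C@H]1CC[C@@](C)(O)[C@@H](c2c(O)c(C(=O)C(C)C)c(O)c(CC=C(C)C)c2O)C1 | intermediate
15 | 3,5-dihydroxy-4-[(1R,2R,5S)-2-hydroxy-2-methyl-5-(prop-1-en-2-yl)cyclohexyl]-2-(2-methylpropanoyl)-6,6-bis(3-methylbut-2-en-1-yl)cyclohexa-2,4-dien-1-one | C=C(C)[C@H]1CC[C@@](C)(O)[C@@H](C2=C(O)C(CC=C(C)C)(CC=C(C)C)C(=O)C(C(=O)C(C)C)=C2O)C1 | target

## Step count and least certain steps

Total step count: 8. Longest linear sequence: 7 steps (steps 1, 2, 4, 5, 6, 7, 8, from 1). The terpene branch from 4 is 6 steps.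

**Step 3 (key step).** Three things may go wrong. The E2 elimination may remove the ring methine hydrogen and give the isopropylidene isomer, which is best separated after step 4. Traces of HI may cleave 4 protically or desilylate 6; both pass through the achiral ketone, and re-silylation of that ketone would erode enantiomeric purity. The fragmentation may also be slow at the low temperature needed to keep 5 intact. The fallback uses the acetylative form of the same cleavage and sets out from 4. BF3·OEt2, Zn(OAc)2 and Ac2O should give (4S)-4-(2-acetoxypropan-2-yl)cyclohex-1-en-1-yl acetate F1, in which the cation is trapped as an acetate and the enol acetate is stable to acid. MeLi and then TMSCl should convert F1 regiospecifically into (4S)-1-(trimethylsilyloxy)-4-[2-(trimethylsilyloxy)propan-2-yl]cyclohex-1-ene F2. Arylation with 3 under the conditions of step 4 should give (2R,4S)-4-(2-hydroxypropan-2-yl)-2-[2,4,6-tris(methoxymethoxy)phenyl]cyclohexan-1-one F3. Dehydration of the tertiary alcohol (SOCl2, pyridine, 0 °C, or Burgess reagent) comes back to the route at 9.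

**Step 4.** Oxidative addition and transmetalation may be slow with the di-ortho-alkoxy, electron-rich bromide, and a Heck reaction at the isopropenyl group may compete. Protodesilylation of 6 would return the achiral ketone, and any re-enolisation of that ketone would leak enantiomeric purity. The fallback reverses the polarity at the other partner and sets out from 6 and 2. The enolonium species made from 6 with PhI(OAc)2 and BF3·OEt2 at −78 °C is trapped by arene 2 as a Friedel–Crafts nucleophile at the former enol carbon. Equilibration with K2CO3 in MeOH comes back at 9. No new isolable compound is involved.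

**Step 5.** Enolisation of the α-aryl ketone may compete with addition, and axial attack would give the C1 epimer. The fallback sets C1 under thermodynamic control and sets out from 9. Corey–Chaykovsky reaction with dimethylsulfoxonium methylide (reversible betaine formation, new C–C bond equatorial) should give (3R,4R,6S)-6-(prop-1-en-2-yl)-4-[2,4,6-tris(methoxymethoxy)phenyl]-1-oxaspiro[2.5]octane F4, with the oxygen axial and cis to the aryl group. Opening at the CH2 with LiEt3BH comes back at 10.

**Step 7.** Acid may ionise the tertiary C1–OH, followed by capture by the neighbouring phenol (dihydrobenzofuran) or elimination, or it may add methanol to the isopropenyl group. The fallback replaces acidolysis by an aprotic acetal-to-silyl exchange and sets out from 12. TESOTf with 2,2′-bipyridyl should give 1-{3-[(1R,2R,5S)-2-hydroxy-2-methyl-5-(prop-1-en-2-yl)cyclohexyl]-2,4,6-tris(triethylsilyloxy)phenyl}-2-methylpropan-1-one F5. Any silylation of the tertiary alcohol would be reversed in the next operation. Fluoride (TBAF, AcOH, THF) comes back at 13.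

**Step 8.** O-Alkylation, incomplete or excessive alkylation, and alkylation at C1′ may all lower the yield of the double C5′ alkylation. The fallback sets out from 13. Tsuji–Trost double C-allylation (allyl methyl carbonate, Pd(PPh3)4; O-allyl products re-ionise, so the C-allyl product accumulates) should give 6,6-diallyl-3,5-dihydroxy-4-[(1R,2R,5S)-2-hydroxy-2-methyl-5-(prop-1-en-2-yl)cyclohexyl]-2-(2-methylpropanoyl)cyclohexa-2,4-dien-1-one F6. Cross-metathesis with 2-methyl-2-butene (Grubbs second-generation catalyst; the 1,1-disubstituted isopropenyl group reacts slowly) comes back at 15.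

## Further compounds

F1 | step 3 | (4S)-4-(2-acetoxypropan-2-yl)cyclohex-1-en-1-yl acetate | CC(=O)OC(C)(C)[C@H]1CCC(OC(C)=O)=CC1
F2 | step 3 | (4S)-1-(trimethylsilyloxy)-4-[2-(trimethylsilyloxy)propan-2-yl]cyclohex-1-ene | CC(C)(O[Si](C)(C)C)[C@H]1CCC(O[Si](C)(C)C)=CC1
F3 | step 3 | (2R,4S)-4-(2-hydroxypropan-2-yl)-2-[2,4,6-tris(methoxymethoxy)phenyl]cyclohexan-1-one | CC(C)(O)[C@H]1CCC(=O)[C@@H](c2c(OCOC)cc(OCOC)cc2OCOC)C1
F0 | step 4 | none | none
F4 | step 5 | (3R,4R,6S)-6-(prop-1-en-2-yl)-4-[2,4,6-tris(methoxymethoxy)phenyl]-1-oxaspiro[2.5]octane | C=C(C)[C@H]1CC[C@@]2(OC2)[C@@H](c3c(OCOC)cc(OCOC)cc3OCOC)C1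
F5 | step 7 | 1-{3-[(1R,2R,5S)-2-hydroxy-2-methyl-5-(prop-1-en-2-yl)cyclohexyl]-2,4,6-tris(triethylsilyloxy)phenyl}-2-methylpropan-1-one | C=C(C)[C@H]1CC[C@@](C)(O)[C@@H](c2c(O[Si](CC)(CC)CC)c(C(=O)C(C)C)c(O[Si](CC)(CC)CC)cc2O[Si](CC)(CC)CC)C1
F6 | step 8 | 6,6-diallyl-3,5-dihydroxy-4-[(1R,2R,5S)-2-hydroxy-2-methyl-5-(prop-1-en-2-yl)cyclohexyl]-2-(2-methylpropanoyl)cyclohexa-2,4-dien-1-one | C=C(C)[C@H]1CC[C@@](C)(O)[C@@H](C2=C(O)C(CC=C)(CC=C)C(=O)C(C(=O)C(C)C)=C2O)C1
A1 | alternative 1 | (1R,2S,4S)-limonene 1,2-oxide (trans-limonene oxide, oxygen cis to isopropenyl) | C=C(C)[C@H]1CC[C@@]2(C)O[C@H]2C1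
A2 | alternative 1 | 3,5-dihydroxy-2-(2-methylpropanoyl)-6,6-bis(3-methylbut-2-en-1-yl)cyclohexa-2,4-dien-1-one | CC(C)C(=O)C1=C(O)C=C(O)C(CC=C(C)C)(CC=C(C)C)C1=O
A3 | alternative 1 | C2 epimer of the target, (1R,2S,4S) on ring A | C=C(C)[C@H]1CC[C@@](C)(O)[C@H](C2=C(O)C(CC=C(C)C)(CC=C(C)C)C(=O)C(C(=O)C(C)C)=C2O)C1
A4 | alternative 2 | 1-{[(4S)-4-(prop-1-en-2-yl)cyclohex-1-en-1-yl]methoxy}-3,5-bis(methoxymethoxy)benzene (aryl perillyl ether) | C=C(C)[C@H]1CCC(COc2cc(OCOC)cc(OCOC)c2)=CC1
A5 | alternative 2 | 3,5-bis(methoxymethoxy)-2-[(1S,5S)-2-methylidene-5-(prop-1-en-2-yl)cyclohexyl]phenol (the cis isomer that would be needed) | C=C(C)[C@H]1CCC(=C)[C@@H](c2c(O)cc(OCOC)cc2OCOC)C1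
A6 | alternative 3 | (+)-β-pinene, (1R,5R)-6,6-dimethyl-2-methylidenebicyclo[3.1.1]heptane | CC1(C)[C@@H]2CCC(=C)[C@H]1C2
A7 | alternative 3 | (−)-nopinone, (1S,5R)-6,6-dimethylbicyclo[3.1.1]heptan-2-one | CC1(C)[C@@H]2CCC(=O)[C@H]1C2
A8 | alternative 3 | 3-[2,4,6-tris(methoxymethoxy)phenyl] derivative of (1S,5R)-nopinone, aryl anti to the gem-dimethyl bridge | CC1(C)[C@@H]2C[C@@H](c3c(OCOC)cc(OCOC)cc3OCOC)C(=O)[C@H]1C2
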